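**Retrosynthetic overview**
1. Target 8 ⇐ dienyl vanillate 6 by a one-flask formal ene hydroxylation: outer-face epoxidation makes the C7–O bond and sets C7, then a cobalt-catalysed epoxide-to-allylic-alcohol transposition creates the (E)-C8=C9 olefin.
2. 6 ⇐ cis-alcohol 4 + unprotected vanillic acid 5 by Mitsunobu esterification, which forms the C1–O bond with inversion.
3. 4 ⇐ racemic ketone 3 by asymmetric hydrogenation with dynamic kinetic resolution, which sets C1 and C10 together.
4. 3 ⇐ germacrone 1 by conjugate reduction of the isopropylidene enone.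
5. Rings: the ten-membered carbocycle is bought intact in germacrone and no C–C bond is made; the only ring formed is the transient oxirane of step 4, opened in the same flask.

Assumption: germacrone is taken as an inexpensive commercial natural product (crystallised on scale from zdravets and zedoary oils); stereodescriptors use the ring locants of the IUPAC names (C1 = ester carbon, C10 = isopropyl-bearing carbon).

**Route**

Step 1
Reactants: 1 germacrone, (3E,7E)-3,7-dimethyl-10-(propan-2-ylidene)cyclodeca-3,7-dien-1-one
Product: 3 (±)-(3E,7E)-3,7-dimethyl-10-(propan-2-yl)cyclodeca-3,7-dien-1-one, via triethylsilyl enol ether 2 (not isolated)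
Conditions: Et3SiH, RhCl(PPh3)3 (1 mol%), PhH, 60 °C; then TBAF, AcOH, THF, 0 °C
Reagents that add atoms: none
Why: Rhodium-catalysed conjugate (1,4-) hydrosilylation touches only the s-cis enone (the isolated trisubstituted ring olefins are inert to RhCl(PPh3)3/Et3SiH and 60 °C is well below the Cope threshold of the 1,5-diene), and buffered fluoride desilylation of 2 protonates C10 without the acid that would cyclise the germacradiene, so C10 is formed racemic on purpose.

Step 2
Reactants: 3 (±)-(3E,7E)-3,7-dimethyl-10-(propan-2-yl)cyclodeca-3,7-dien-1-one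
Product: 4 (1R,3E,7E,10R)-3,7-dimethyl-10-(propan-2-yl)cyclodeca-3,7-dien-1-ol (hydroxyl and isopropyl cis)
Conditions: H2 (8 atm), RuCl2[(S)-binap][(R,R)-dpen] (0.5 mol%), t-BuOK (4 mol%), i-PrOH, 25 °C
Reagents that add atoms: none
Why: Noyori-type asymmetric ketone hydrogenation with dynamic kinetic resolution, in which t-BuOK epimerises C10 through the enolate faster than reduction while the chiral RuH/NH2 catalyst reduces the (10R)-ketone from the peripheral face anti to the isopropyl group (the behaviour of 2-isopropylcyclohexanone), setting C10 (R) and C1 (R) together and leaving the olefins untouched.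

Step 3
Reactants: 4 (1R,3E,7E,10R)-3,7-dimethyl-10-(propan-2-yl)cyclodeca-3,7-dien-1-ol; 5 vanillic acid (4-hydroxy-3-methoxybenzoic acid)
Product: 6 (1S,3E,7E,10R)-3,7-dimethyl-10-(propan-2-yl)cyclodeca-3,7-dien-1-yl 4-hydroxy-3-methoxybenzoate
Conditions: PPh3, DIAD, THF, 0 to 25 °C
Reagents that add atoms: none
Why: Mitsunobu esterification, in which the alkoxyphosphonium ion of 4 is displaced by the vanillate carboxylate in an SN2 step that forms the C1–O ester bond with inversion (1R to 1S), and because the betaine deprotonates the carboxylic acid (pKa about 4.5) rather than the phenol (pKa about 9) the acid is used unprotected.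

Step 4
Reactants: 6 (1S,3E,7E,10R)-3,7-dimethyl-10-(propan-2-yl)cyclodeca-3,7-dien-1-yl 4-hydroxy-3-methoxybenzoate
Product: 8 (1S,3E,7R,8E,10S)-7-hydroxy-3,7-dimethyl-10-(propan-2-yl)cyclodeca-3,8-dien-1-yl 4-hydroxy-3-methoxybenzoate (target), via trans-7,8-epoxide 7 (not isolated)
Conditions: DMDO (1.0 equiv), acetone/CH2Cl2, −40 °C, then evaporate at 0 °C; Co(dmgH)2(py)Cl (10 mol%), NaBH4 (20 mol%), degassed MeOH/MeCN, 450 nm LED, 20 °C
Reagents that add atoms: dimethyldioxirane, CC1(C)OO1
Why: Proposed new method: a one-flask formal ene hydroxylation in which dimethyldioxirane first transfers oxygen concertedly (dioxirane epoxidation) to the exposed outer face of the C7=C8 olefin of the crown conformer (isopropyl and aroyloxy pseudo-equatorial, the C3=C4 olefin being deactivated by the homoallylic ester), forming the C7–O bond and fixing C7 as R, after which monovalent cobalt generated from Co(dmgH)2(py)Cl opens epoxide 7 by SN2 attack at the secondary C8, and light-induced Co–C homolysis followed by β-hydrogen abstraction by divalent cobalt from C9 (the only β-hydrogens, C7 being quaternary, and the ring torsion about C8–C9 aligning the rotamer that leads to the E-olefin) gives the (E)-C8=C9 olefin and a cobalt hydride that is deprotonated back to monovalent cobalt, so the C7–O bond and its configuration survive a redox-neutral transposition; the closest known reactions are the cyanocobalamin (C63H88CoN14O14P)-catalysed isomerisation of simple meso epoxides to allylic alcohols and the photochemical dehydrocobaltation of alkylcobaloximes, neither shown for a trisubstituted medium-ring epoxide or for delivery of a tertiary allylic alcohol.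

**Compound list**
1 | germacrone, (3E,7E)-3,7-dimethyl-10-(propan-2-ylidene)cyclodeca-3,7-dien-1-one | O=C1C/C(C)=C/CC/C(C)=C/CC1=C(C)C | starting material
2 | triethyl{[(1Z,4E,8E)-5,9-dimethyl-2-(propan-2-yl)cyclodeca-1,4,8-trien-1-yl]oxy}silane | CC[Si](CC)(CC)O/C1=C(C(C)C)/C/C=C(C)/CC/C=C(C)/C1 | intermediate (not isolated)
3 | (±)-(3E,7E)-3,7-dimethyl-10-(propan-2-yl)cyclodeca-3,7-dien-1-one | O=C1C/C(C)=C/CC/C(C)=C/CC1C(C)C | intermediate
4 | (1R,3E,7E,10R)-3,7-dimethyl-10-(propan-2-yl)cyclodeca-3,7-dien-1-ol | O[C@@H]1C/C(C)=C/CC/C(C)=C/C[C@@H]1C(C)C | intermediate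
5 | vanillic acid, 4-hydroxy-3-methoxybenzoic acid | COc1cc(C(=O)O)ccc1O | starting material
6 | (1S,3E,7E,10R)-3,7-dimethyl-10-(propan-2-yl)cyclodeca-3,7-dien-1-yl 4-hydroxy-3-methoxybenzoate | COc1cc(C(=O)O[C@H]2C/C(C)=C/CC/C(C)=C/C[C@@H]2C(C)C)ccc1O | intermediate
7 | (1S,3E,7R,8R,10R)-7,8-epoxy-3,7-dimethyl-10-(propan-2-yl)cyclodec-3-en-1-yl 4-hydroxy-3-methoxybenzoate | COc1cc(C(=O)O[C@H]2C/C(C)=C/CC[C@@]3(C)O[C@@H]3C[C@@H]2C(C)C)ccc1O | intermediate (not isolated)
8 | (1S,3E,7R,8E,10S)-7-hydroxy-3,7-dimethyl-10-(propan-2-yl)cyclodeca-3,8-dien-1-yl 4-hydroxy-3-methoxybenzoate | COc1cc(C(=O)O[C@H]2C/C(C)=C/CC[C@@](C)(O)/C=C/[C@@H]2C(C)C)ccc1O | target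

**Totals and risks**
Total step count: 4. Longest linear sequence: 4 (from germacrone).

Step 4 (the new step). Likely failures are a slow SN2 opening at C8 (the backside of that carbon faces the ring interior) and transannular cyclisation of the C8 radical onto the C3=C4 olefin. Some 3,4-epoxide may also form in the first operation. The fallback uses known chemistry, sets out from 6 and returns at 8. The dimethyldioxirane epoxidation is run alone and epoxide 7 is isolated on base-washed silica. PhSeSePh/NaBH4 in EtOH at 78 °C then opens it at C8 in a two-electron SN2 step (no radical) to give the anti β-hydroxy selenide F1. H2O2/pyridine in THF at 0 °C gives the selenoxide F2, which undergoes syn elimination at 25 °C away from the carbinol carbon (C7 has no hydrogen) to give 8. This is the Sharpless–Lauer epoxide-to-allylic-alcohol sequence.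

Step 2. Likely failures are base-induced migration of the β,γ-placed C3=C4 olefin into conjugation and low cis selectivity in the flexible ring. If the sense of induction is opposite, the mirror-image catalyst RuCl2[(R)-binap][(S,S)-dpen] is used. The fallback sets out from 3 and returns at 4. Racemic 3 is reduced without base under reagent control with (S)-Me-CBS/BH3·SMe2 in THF at −40 °C, which gives (1R)-carbinols from both ketone enantiomers: 4 and its C10 epimer, the (1R,10S)-alcohol F3. These diastereomers are separated. F3 is recycled by Dess–Martin oxidation to the (10S)-ketone F4, which DBU racemises back to 3.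

Step 3. The likely failure is E2 elimination of the hindered alkoxyphosphonium ion (towards the conjugated diene) instead of substitution. The fallback avoids SN2 at C1, sets out from 4 and returns at 6. Dess–Martin oxidation of 4 gives the enantioenriched (10R)-ketone F5. Thermodynamically controlled single-electron reduction (samarium diiodide, H2O, Et3N, THF, 0 °C) gives the trans (1S,10R)-alcohol F6. Retentive acylation with commercial 4-acetoxy-3-methoxybenzoic acid (EDC, DMAP, CH2Cl2) gives the acetate-protected ester F7. Selective methanolysis of the aryl acetate (K2CO3, MeOH, 0 °C) then gives 6.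

**Further compounds**
F1 | step 4 | (1S,3E,7R,8S,10R)-7-hydroxy-3,7-dimethyl-8-(phenylselanyl)-10-(propan-2-yl)cyclodec-3-en-1-yl 4-hydroxy-3-methoxybenzoate | COc1cc(C(=O)O[C@H]2C/C(C)=C/CC[C@@](C)(O)[C@@H]([Se]c3ccccc3)C[C@@H]2C(C)C)ccc1O
F2 | step 4 | selenoxide of F1 (8-benzeneseleninyl, not isolated) | COc1cc(C(=O)O[C@H]2C/C(C)=C/CC[C@@](C)(O)[C@@H]([Se](=O)c3ccccc3)C[C@@H]2C(C)C)ccc1O
F3 | step 2 | (1R,3E,7E,10S)-3,7-dimethyl-10-(propan-2-yl)cyclodeca-3,7-dien-1-ol | O[C@@H]1C/C(C)=C/CC/C(C)=C/C[C@H]1C(C)C
F4 | step 2 | (3E,7E,10S)-3,7-dimethyl-10-(propan-2-yl)cyclodeca-3,7-dien-1-one | O=C1C/C(C)=C/CC/C(C)=C/C[C@H]1C(C)C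
F5 | step 3 | (3E,7E,10R)-3,7-dimethyl-10-(propan-2-yl)cyclodeca-3,7-dien-1-one | O=C1C/C(C)=C/CC/C(C)=C/C[C@@H]1C(C)C
F6 | step 3 | (1S,3E,7E,10R)-3,7-dimethyl-10-(propan-2-yl)cyclodeca-3,7-dien-1-ol | O[C@H]1C/C(C)=C/CC/C(C)=C/C[C@@H]1C(C)C
F7 | step 3 | (1S,3E,7E,10R)-3,7-dimethyl-10-(propan-2-yl)cyclodeca-3,7-dien-1-yl 4-acetoxy-3-methoxybenzoate | COc1cc(C(=O)O[C@H]2C/C(C)=C/CC/C(C)=C/C[C@@H]2C(C)C)ccc1OC(C)=O
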